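You read this flask at 20 h, but the readings stop at 4.00 h, so the task is to cross that gap.

common to all: Sbt 15 mM; Ctl 0.5 mol%
- cedar: Rea 1.2 equiv (fed, over 3.0 h); the very flask that is asked about, followed so far
- flask: Rea 1.20 equiv (fed, over 3.0 h); time 20 h

cedar run (percent of the Sbt charged)

| time / h | Pdt / % | Sbt / % |
|---|---|---|
| 0.333 | 1.0 | 97.8 |
| 0.500 | 0.1 | 99.5 |
| 0.667 | 0.7 | 99.4 |
| 1.00 | 1.5 | 96.6 |
| 1.50 | 5.2 | 94.8 |
| 2.50 | 9.9 | 89.5 |
| 4.00 | 16.5 | 84.4 |

(each reading ± 1 percentage point)

- the analysis behind the earlier runs scatters by 1 percentage point, standard deviation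
- a reading or a percentage of Pdt counts all its forms, free or not

- the Pdt in the flask at 20 h, as a percentage of the Sbt charged
- the Sbt in the flask at 20 h, as a percentage of the Sbt charged

In the first instants the feed of Rea has only begun. By 1.00 h it has brought in 0.400 equiv of Rea against 0.5 mol% of Ctl, yet Pdt reads 1.5 % with a scatter of 1 percentage point, so Pdt trails the feed.

In the middle, from 1.50 h to 4.00 h, Sbt goes from 94.8 % to 84.4 %, and the readings show no break when the feed ends at 3.0 h. Go to logarithms. If the loss is pseudo-first-order, the logarithm of the fraction left falls on a straight line, here with a slope of 0.0465 h⁻¹. That gives 14.9 h for the half-life of Sbt, the time in which the fraction left falls by half; it is a reading and carries the scatter.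

For the end, the last reading shows 15.6 % of the Sbt gone, so the order is your assumption and not a finding. On that assumption, the 16.0 h after the last reading are 1.07 half-lives, so you commit to 40.1 % Sbt and the other 59.9 % as Pdt.

The forecast says 62 % Pdt and 38 % Sbt, less Sbt than your figure: “I expect about 62%, with wide uncertainty, and the balance as Sbt.”

At 20 h the flask holds 58.2 % Pdt and 27.3 % Sbt.

    Rea + Ctl → Imd (k = 2700 M⁻¹ h⁻¹)
    Sbt + Imd → Imd2 (k = 2500 M⁻¹ h⁻¹)
    Imd2 → Imd3 (k = 54.0 h⁻¹)
    Imd3 → Ctl + Pdt (k = 750 h⁻¹)
    Ctl + Pdt ⇌ Imd4, settled at all times (K = 180 M⁻¹)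
    Pdt ⇌ Ofp (K = 19.0, k = 0.0200 h⁻¹)

Beside them stands 14.5 % of Ofp. Taken as one first-order fall from the start to 20 h, Sbt has an average half-life of 10.7 h, shorter than the 14.9 h you read. A neighbour flask charged with 3.8 mM of Sbt, at the same equivalents and loading, has its Ctl and its Rea diluted 3.95-fold. Stretching the half-life by that factor gives 42.1 h and 72.0 % Sbt left, and that neighbour holds 63.6 % Sbt at 20 h.

The runs are simulated from invented constants; the scatter is artificial.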